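Locants (elemane numbering): ring C5–C10; C5 bears C4(=C3H2)–C15HO, C6 and C9 bear the angelates, C7–C11(=C13H2)–C12(=O)–O–C8 is the lactone, C10 bears C14H3 and the epoxide C1–C2. Target ⇒ C9 angeloylation and lactol oxidation ⇒ lactol from anti opening of a C8–C9 epoxide by the C12 aldehyde hydrate; both C=CH2 units by α-methylenation of CH2–CHO arms on C5 and C7.
⇒ cyclohexene 14: C8=C9 from the C9 ketone via its enol triflate; epoxide C1–C2 from a chloroacetyl group on C10 by reagent-controlled reduction; C6–O and the C7 arm from a cis-fused cyclobutanone by Baeyer–Villiger oxidation and reduction.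
⇒ quaternary C10 by C-acylation of silyl enol ether 7; 7 ⇒ disconnection of C5–C6 and C7–C8: endo Diels–Alder reaction of 2-silyloxydiene 4 (C8=C9–C10=C5) with cyclobut-2-enone 6 (C6=C7).
Enabling feature: on ring C5–C10 the C4 arm on C5, the oxygen on C6 and the C11 arm on C7 are contiguous and mutually cis, and C9, para to C6, carries oxygen; a cis-fused C6–C(=O)–CH2–C7 cyclobutanone (C6–O after oxygen insertion) is the retron of a cyclobutenone cycloaddition to a 2-silyloxydiene.
Ring order: carbocycle C5–C10 with fused cyclobutanone (step 4) → temporary γ-lactone on O6 (step 6) → epoxide C1–C2 (step 7) → lactone ring C7–C11–C12–O–C8 (steps 16, 17).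

Key step: step 4

Assumption: the sense of induction of the chiral Lewis acid in step 4 is taken as drawn for 7; should it prove opposite, the mirror-image catalyst is used and nothing else changes.

Step 1
Reactants: 1 3-[(tert-butyldimethylsilyl)oxy]propanal; 2 3-(triphenyl-λ5-phosphanylidene)butan-2-one
Product: 3 (E)-6-[(tert-butyldimethylsilyl)oxy]-3-methylhex-3-en-2-one
Conditions: toluene, 90 °C
Reagents that add atoms: none
Why: Wittig olefination with a stabilised acylphosphorane should give the (E)-enone under thermodynamic control, the geometry that later holds the C5 side chain "outside" in the diene.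

Step 2
Reactants: 3 (E)-6-[(tert-butyldimethylsilyl)oxy]-3-methylhex-3-en-2-one
Product: 4 (E)-2,6-bis[(tert-butyldimethylsilyl)oxy]-3-methylhexa-1,3-diene
Conditions: TBSOTf, Et3N, CH2Cl2, −78 → 0 °C
Reagents that add atoms: tert-butyldimethylsilyl triflate, CC(C)(C)[Si](C)(C)OS(=O)(=O)C(F)(F)F
Why: soft enolisation and O-silylation (silyl enol ether formation) at the only α-methyl group should give the cross-conjugated 2-silyloxydiene with the (E)-alkene untouched.

Step 3
Reactants: 5 3-bromocyclobutan-1-one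
Product: 6 cyclobut-2-en-1-one
Conditions: n-Bu3N, neat, 20 °C, reduced pressure, distillate trapped at −78 °C and taken up in CH2Cl2
Reagents that add atoms: none
Why: amine-induced E1cB dehydrobromination of the β-bromoketone, the volatile enone being distilled out as it forms and used at once.

Step 4
Reactants: 4 (E)-2,6-bis[(tert-butyldimethylsilyl)oxy]-3-methylhexa-1,3-diene; 6 cyclobut-2-en-1-one
Product: 7 all-cis 3-(tert-butyldimethylsilyloxy)-5-[2-(tert-butyldimethylsilyloxy)ethyl]-4-methylbicyclo[4.2.0]oct-3-en-7-one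
Conditions: (S)-3,3-diphenyl-1-(2-methylphenyl)tetrahydro-1H,3H-pyrrolo[1,2-c][1,3,2]oxazaborole·HNTf2 (20 mol %), CH2Cl2, −78 °C, slow addition of 6
Reagents that add atoms: none
Why: Normal-demand [4+2] cycloaddition (Diels–Alder reaction) of the 2-silyloxydiene with the strained, Lewis-acid-activated enone; the closest known reaction types are the endo-selective cycloaddition of cyclobut-2-enone to silyloxydienes and the oxazaborolidinium-catalysed Diels–Alder reaction of cyclic enones. The carbocycle C5–C10 is closed in one suprafacial [4πs+2πs] event, C5–C6 and C7–C8 forming together while the four-membered ring stays cis-fused. Regiochemistry: the silyloxy group on C9 makes C8 the nucleophilic terminus, which bonds to the enone β-carbon C7, and the alkyl group on C5 reinforces this, so the "para" and "ortho" preferences coincide. C6 and C7 are cis because both belong to the cyclic dienophile; C5 is set cis to them by the endo transition state together with the (E) geometry of C10=C5; the absolute configuration comes from the chiral boron Lewis acid on the ketone oxygen, which blocks one enone face. The step needs endo over exo selectivity, secured by the carbonyl-under-diene preference that is strong for cyclobutenone, and it needs the catalysed path to outrun the background reaction, which low temperature and slow addition of 6 should secure.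

Step 5
Reactants: 7 all-cis 3-(tert-butyldimethylsilyloxy)-5-[2-(tert-butyldimethylsilyloxy)ethyl]-4-methylbicyclo[4.2.0]oct-3-en-7-one; 8 chloroacetyl chloride
Product: 9 4-(chloroacetyl)-5-[2-(tert-butyldimethylsilyloxy)ethyl]-4-methylbicyclo[4.2.0]octane-3,7-dione
Conditions: ZnCl2 (0.2 equiv), CH2Cl2/Et2O, −20 → 20 °C
Reagents that add atoms: none
Why: Lewis-acid-catalysed C-acylation of a silyl enol ether should form the quaternary centre C10, the acyl chloride approaching anti to the adjacent C5 side chain and to the concave cis-fused cyclobutanone, so that C1 ends up trans and the methyl group cis to the C5 arm.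

Step 6
Reactants: 9 4-(chloroacetyl)-5-[2-(tert-butyldimethylsilyloxy)ethyl]-4-methylbicyclo[4.2.0]octane-3,7-dione
Product: 10 cis-fused 6-(chloroacetyl)-7-[2-(tert-butyldimethylsilyloxy)ethyl]-6-methylhexahydro-1-benzofuran-2,5-dione
Conditions: mCPBA, CH2Cl2, 0 °C
Reagents that add atoms: 3-chloroperbenzoic acid, OOC(=O)c1cccc(Cl)c1
Why: Baeyer–Villiger oxidation is fastest at the strained cyclobutanone and the more substituted carbon C6 migrates with retention, which should place O6 cis to the C5 and C7 substituents, while the hindered cyclohexanone and the α-chloroketone react far more slowly.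

Step 7
Reactants: 10 cis-fused 6-(chloroacetyl)-7-[2-(tert-butyldimethylsilyloxy)ethyl]-6-methylhexahydro-1-benzofuran-2,5-dione
Product: 12 7-[2-(tert-butyldimethylsilyloxy)ethyl]-6-methyl-6-[(2R)-oxiran-2-yl]hexahydro-1-benzofuran-2,5-dione, via chlorohydrin 11 (not isolated)
Conditions: (R)-1-methyl-3,3-diphenyltetrahydro-1H,3H-pyrrolo[1,2-c][1,3,2]oxazaborole (10 mol %), BH3·SMe2, THF, −20 °C; then DBU, CH2Cl2, 0 °C
Reagents that add atoms: none
Why: Corey–Bakshi–Shibata reduction of the activated chloromethyl ketone (large group quaternary C10, small group CH2Cl) should set C1 as (R) under reagent control, and the base then closes the epoxide by intramolecular Williamson displacement without touching C1.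

Step 8
Reactants: 12 7-[2-(tert-butyldimethylsilyloxy)ethyl]-6-methyl-6-[(2R)-oxiran-2-yl]hexahydro-1-benzofuran-2,5-dione
Product: 13 enol triflate of 12 (C8=C9–OTf)
Conditions: KN(SiMe3)2, PhNTf2, THF, −78 °C
Reagents that add atoms: N-phenylbis(trifluoromethanesulfonimide), O=S(=O)(N(c1ccccc1)S(=O)(=O)C(F)(F)F)C(F)(F)F
Why: kinetic enolate formation and O-sulfonylation (enol triflate synthesis) can only occur toward C8 because C10 is quaternary, and the ketone is deprotonated before the less acidic lactone.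

Step 9
Reactants: 13 enol triflate of 12 (C8=C9–OTf)
Product: 14 7-[2-(tert-butyldimethylsilyloxy)ethyl]-6-methyl-6-[(2R)-oxiran-2-yl]-3a,6,7,7a-tetrahydro-1-benzofuran-2(3H)-one
Conditions: Pd(OAc)2 (5 mol %), PPh3, HCO2H, n-Bu3N, DMF, 60 °C
Reagents that add atoms: none
Why: palladium-catalysed formate reduction of a vinyl triflate should give the C8=C9 alkene that will later receive both oxygens.

Step 10
Reactants: 14 7-[2-(tert-butyldimethylsilyloxy)ethyl]-6-methyl-6-[(2R)-oxiran-2-yl]-3a,6,7,7a-tetrahydro-1-benzofuran-2(3H)-one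
Product: 15 6-[2-(tert-butyldimethylsilyloxy)ethyl]-2-(2-hydroxyethyl)-5-methyl-5-[(2R)-oxiran-2-yl]cyclohex-3-en-1-ol
Conditions: LiBH4, THF, 0 → 20 °C
Reagents that add atoms: none
Why: hydride reduction of the γ-lactone to the diol should free O6 and turn C12 into a primary alcohol, while the hindered terminal epoxide, the alkene and the silyl ether are left.

Step 11
Reactants: 15 6-[2-(tert-butyldimethylsilyloxy)ethyl]-2-(2-hydroxyethyl)-5-methyl-5-[(2R)-oxiran-2-yl]cyclohex-3-en-1-ol
Product: 16 2,6-bis[2-(tert-butyldimethylsilyloxy)ethyl]-5-methyl-5-[(2R)-oxiran-2-yl]cyclohex-3-en-1-ol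
Conditions: TBSCl, imidazole, CH2Cl2, 0 °C
Reagents that add atoms: tert-butyldimethylsilyl chloride, CC(C)(C)[Si](C)(C)Cl
Why: silylation should be selective for the primary alcohol over the flanked secondary C6 hydroxyl.

Step 12
Reactants: 16 2,6-bis[2-(tert-butyldimethylsilyloxy)ethyl]-5-methyl-5-[(2R)-oxiran-2-yl]cyclohex-3-en-1-ol; 17 angelic acid
Product: 18 2,6-bis[2-(tert-butyldimethylsilyloxy)ethyl]-5-methyl-5-[(2R)-oxiran-2-yl]cyclohex-3-en-1-yl (Z)-2-methylbut-2-enoate
Conditions: 2,4,6-trichlorobenzoyl chloride, Et3N, toluene, 20 °C; then 16, DMAP (cat.), 80 °C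
Reagents that add atoms: none
Why: Yamaguchi esterification through the mixed anhydride should acylate the hindered C6 hydroxyl without Z to E isomerisation of the angelate and without touching a stereocentre.

Step 13
Reactants: 18 2,6-bis[2-(tert-butyldimethylsilyloxy)ethyl]-5-methyl-5-[(2R)-oxiran-2-yl]cyclohex-3-en-1-yl (Z)-2-methylbut-2-enoate
Product: 19 2,6-bis(2-hydroxyethyl)-5-methyl-5-[(2R)-oxiran-2-yl]cyclohex-3-en-1-yl (Z)-2-methylbut-2-enoate
Conditions: Bu4NF, AcOH, THF, 0 → 20 °C
Reagents that add atoms: none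
Why: buffered fluoride desilylation should free both primary alcohols while ester and epoxide survive.

Step 14
Reactants: 19 2,6-bis(2-hydroxyethyl)-5-methyl-5-[(2R)-oxiran-2-yl]cyclohex-3-en-1-yl (Z)-2-methylbut-2-enoate
Product: 20 5-methyl-5-[(2R)-oxiran-2-yl]-2,6-bis(2-oxoethyl)cyclohex-3-en-1-yl (Z)-2-methylbut-2-enoate
Conditions: Dess–Martin periodinane, CH2Cl2, 0 → 20 °C
Reagents that add atoms: none
Why: Dess–Martin oxidation of both primary alcohols should give the dialdehyde without epimerisation, since C5 and C7 are β to the new carbonyl groups.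

Step 15
Reactants: 20 5-methyl-5-[(2R)-oxiran-2-yl]-2,6-bis(2-oxoethyl)cyclohex-3-en-1-yl (Z)-2-methylbut-2-enoate
Product: 21 5-methyl-5-[(2R)-oxiran-2-yl]-2,6-bis(3-oxoprop-1-en-2-yl)cyclohex-3-en-1-yl (Z)-2-methylbut-2-enoate
Conditions: CH2=NMe2+ I−, Et3N, CH2Cl2, 20 °C
Reagents that add atoms: N,N-dimethylmethyleneiminium iodide (Eschenmoser's salt), C=[N+](C)C.[I-]
Why: twofold Mannich addition and amine elimination (aldehyde α-methylenation) should introduce C3 and C13 and so create both acrolein units in one operation.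

Step 16
Reactants: 21 5-methyl-5-[(2R)-oxiran-2-yl]-2,6-bis(3-oxoprop-1-en-2-yl)cyclohex-3-en-1-yl (Z)-2-methylbut-2-enoate
Product: 23 9-O-deangeloyl target with C12 as the lactol (anomer mixture), via bis-epoxide 22 (not isolated)
Conditions: dimethyldioxirane, acetone, −20 → 0 °C; then pyridinium p-toluenesulfonate (5 mol %), THF/H2O, 20 °C
Reagents that add atoms: dimethyldioxirane, CC1(C)OO1; water, O
Why: epoxidation should occur at the only electron-rich alkene C8=C9 from the face opposite the C10 methyl, the two arms and the C6 ester; the hydrate of the C12 aldehyde then opens the epoxide at the non-neopentyl C8 from the other face (5-exo, anti), which sets O8 cis to C11 and the C9 hydroxyl trans to O8.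

Step 17
Reactants: 23 9-O-deangeloyl target with C12 as the lactol (anomer mixture)
Product: 24 9-O-deangeloyl target (C9 hydroxy α-methylene-γ-lactone)
Conditions: MnO2, CH2Cl2, 20 °C
Reagents that add atoms: none
Why: oxidation of the allylic-type lactol to the α-methylene-γ-lactone should leave the neopentyl secondary alcohol and the enal untouched.

Step 18
Reactants: 24 9-O-deangeloyl target (C9 hydroxy α-methylene-γ-lactone); 17 angelic acid
Product: 25 target CNP0291490.2
Conditions: 2,4,6-trichlorobenzoyl chloride, Et3N, toluene, 20 °C; then 24, DMAP (cat.), 60 °C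
Reagents that add atoms: none
Why: a second Yamaguchi esterification should place the angelate on the C9 hydroxyl, the only free alcohol, with retention at C9.

Compound list
1 | 3-[(tert-butyldimethylsilyl)oxy]propanal | O=CCCO[Si](C)(C)C(C)(C)C | starting material
2 | 3-(triphenyl-λ5-phosphanylidene)butan-2-one | CC(=O)C(C)=P(c1ccccc1)(c1ccccc1)c1ccccc1 | starting material
3 | (E)-6-[(tert-butyldimethylsilyl)oxy]-3-methylhex-3-en-2-one | CC(=O)/C(C)=C/CCO[Si](C)(C)C(C)(C)C | intermediate
4 | (E)-2,6-bis[(tert-butyldimethylsilyl)oxy]-3-methylhexa-1,3-diene | C=C(O[Si](C)(C)C(C)(C)C)/C(C)=C/CCO[Si](C)(C)C(C)(C)C | intermediate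
5 | 3-bromocyclobutan-1-one | O=C1CC(Br)C1 | starting material
6 | cyclobut-2-en-1-one | O=C1C=CC1 | intermediate
7 | all-cis 3-(tert-butyldimethylsilyloxy)-5-[2-(tert-butyldimethylsilyloxy)ethyl]-4-methylbicyclo[4.2.0]oct-3-en-7-one (H1, H5, H6 on one face; C1, C5, C6 are target C7, C5, C6) | [C@@H]1(CCO[Si](C)(C)C(C)(C)C)[C@@H]2C(=O)C[C@@H]2CC(O[Si](C)(C)C(C)(C)C)=C1C | intermediate
8 | chloroacetyl chloride | ClCC(Cl)=O | starting material
9 | 4-(chloroacetyl)-5-[2-(tert-butyldimethylsilyloxy)ethyl]-4-methylbicyclo[4.2.0]octane-3,7-dione (chloroacetyl trans, methyl cis to the C5 side chain) | [C@@H]1(CCO[Si](C)(C)C(C)(C)C)[C@@H]2C(=O)C[C@@H]2CC(=O)[C@@]1(C)C(=O)CCl | intermediate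
10 | cis-fused 6-(chloroacetyl)-7-[2-(tert-butyldimethylsilyloxy)ethyl]-6-methylhexahydro-1-benzofuran-2,5-dione (O1 on target C6) | [C@@H]1(CCO[Si](C)(C)C(C)(C)C)[C@@H]2OC(=O)C[C@@H]2CC(=O)[C@@]1(C)C(=O)CCl | intermediate
11 | 6-[(1R)-2-chloro-1-hydroxyethyl] analogue of 10 (chlorohydrin) | [C@@H]1(CCO[Si](C)(C)C(C)(C)C)[C@@H]2OC(=O)C[C@@H]2CC(=O)[C@@]1(C)[C@@H](O)CCl | intermediate
12 | 7-[2-(tert-butyldimethylsilyloxy)ethyl]-6-methyl-6-[(2R)-oxiran-2-yl]hexahydro-1-benzofuran-2,5-dione | [C@@H]1(CCO[Si](C)(C)C(C)(C)C)[C@@H]2OC(=O)C[C@@H]2CC(=O)[C@@]1(C)[C@@H]3CO3 | intermediate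
13 | enol triflate of 12 (C8=C9–OTf) | [C@@H]1(CCO[Si](C)(C)C(C)(C)C)[C@@H]2OC(=O)C[C@@H]2C=C(OS(=O)(=O)C(F)(F)F)[C@@]1(C)[C@@H]3CO3 | intermediate
14 | 7-[2-(tert-butyldimethylsilyloxy)ethyl]-6-methyl-6-[(2R)-oxiran-2-yl]-3a,6,7,7a-tetrahydro-1-benzofuran-2(3H)-one | [C@@H]1(CCO[Si](C)(C)C(C)(C)C)[C@@H]2OC(=O)C[C@@H]2C=C[C@@]1(C)[C@@H]3CO3 | intermediate
15 | 6-[2-(tert-butyldimethylsilyloxy)ethyl]-2-(2-hydroxyethyl)-5-methyl-5-[(2R)-oxiran-2-yl]cyclohex-3-en-1-ol (substituents on C1, C2, C6 and the 5-methyl all cis) | [C@@H]1(CCO[Si](C)(C)C(C)(C)C)[C@H](O)[C@H](CCO)C=C[C@@]1(C)[C@@H]3CO3 | intermediate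
16 | 2,6-bis[2-(tert-butyldimethylsilyloxy)ethyl]-5-methyl-5-[(2R)-oxiran-2-yl]cyclohex-3-en-1-ol | [C@@H]1(CCO[Si](C)(C)C(C)(C)C)[C@H](O)[C@H](CCO[Si](C)(C)C(C)(C)C)C=C[C@@]1(C)[C@@H]3CO3 | intermediate
17 | angelic acid, (Z)-2-methylbut-2-enoic acid | C/C=C(/C)C(=O)O | starting material
18 | 2,6-bis[2-(tert-butyldimethylsilyloxy)ethyl]-5-methyl-5-[(2R)-oxiran-2-yl]cyclohex-3-en-1-yl (Z)-2-methylbut-2-enoate | [C@@H]1(CCO[Si](C)(C)C(C)(C)C)[C@H](OC(=O)/C(C)=C\C)[C@H](CCO[Si](C)(C)C(C)(C)C)C=C[C@@]1(C)[C@@H]3CO3 | intermediate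
19 | 2,6-bis(2-hydroxyethyl)-5-methyl-5-[(2R)-oxiran-2-yl]cyclohex-3-en-1-yl (Z)-2-methylbut-2-enoate | [C@@H]1(CCO)[C@H](OC(=O)/C(C)=C\C)[C@H](CCO)C=C[C@@]1(C)[C@@H]3CO3 | intermediate
20 | 5-methyl-5-[(2R)-oxiran-2-yl]-2,6-bis(2-oxoethyl)cyclohex-3-en-1-yl (Z)-2-methylbut-2-enoate | [C@@H]1(CC=O)[C@H](OC(=O)/C(C)=C\C)[C@H](CC=O)C=C[C@@]1(C)[C@@H]3CO3 | intermediate
21 | 5-methyl-5-[(2R)-oxiran-2-yl]-2,6-bis(3-oxoprop-1-en-2-yl)cyclohex-3-en-1-yl (Z)-2-methylbut-2-enoate | [C@@H]1(C(=C)C=O)[C@H](OC(=O)/C(C)=C\C)[C@H](C(=C)C=O)C=C[C@@]1(C)[C@@H]3CO3 | intermediate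
22 | C8–C9 epoxide of 21 (epoxide oxygen trans to the ester, cis to the oxiranyl group) | [C@@H]1(C(=C)C=O)[C@H](OC(=O)/C(C)=C\C)[C@H](C(=C)C=O)[C@H]4O[C@H]4[C@@]1(C)[C@@H]3CO3 | intermediate
23 | 9-O-deangeloyl target with C12 as the lactol (anomer mixture) | [C@@H]1(C(=C)C=O)[C@H](OC(=O)/C(C)=C\C)[C@@H]2C(=C)C(O)O[C@@H]2[C@@H](O)[C@@]1(C)[C@@H]3CO3 | intermediate
24 | 9-O-deangeloyl target (C9 hydroxy α-methylene-γ-lactone) | [C@@H]1(C(=C)C=O)[C@H](OC(=O)/C(C)=C\C)[C@@H]2C(=C)C(=O)O[C@@H]2[C@@H](O)[C@@]1(C)[C@@H]3CO3 | intermediate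
25 | CNP0291490.2 | C=C1C(=O)O[C@H]2[C@@H]1[C@@H](OC(=O)/C(C)=C\C)[C@@H](C(=C)C=O)[C@](C)([C@@H]1CO1)[C@@H]2OC(=O)/C(C)=C\C | target

Total step count: 18. Longest linear sequence: 17 (steps 1, 2 and 4–18; step 3 is a one-step branch).

Steps most likely to fail

Step 4. What may go wrong: loss of enantiofacial control because the uncatalysed cycloaddition of the very reactive enone competes, or consumption of 6 by Lewis-acid-induced polymerisation. Fallback: setting out from 4 and 6, the cycloaddition is run without catalyst (toluene, 0 → 20 °C), which should give 7 as the racemate, that is together with its enantiomer F1. The mixture is taken through steps 5 and 6, giving the enantiomeric triketone F2 and the enantiomeric lactone F3 beside 9 and 10. The reagent-controlled reduction and ring closure of step 7 then turn the two enantiomers into diastereomers, 12 and the (2R)-oxiranyl ketone on the mirror-image ring F4, which are separated by chromatography. The route is rejoined at 12.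

Step 16. What may go wrong: over-oxidation of the two aldehyde groups by the dioxirane, poor face selectivity once both enals are present, or acid-induced opening of the C1–C2 epoxide by the new C9 hydroxyl. Fallback: setting out from 18, the ring alkene is epoxidised first with mCPBA (CH2Cl2, 0 °C), where no aldehyde and no other nucleophilic alkene is present, to the C8–C9 epoxide F5. Cold buffered Bu4NF/AcOH should give the epoxy diol F6, Dess–Martin oxidation the epoxy dialdehyde F7, and Eschenmoser methylenation the bis-epoxide 22. The route is rejoined at 22, which is cyclised to 23 as in the second stage of step 16.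

Step 5. What may go wrong: slow C-acylation at the fully substituted enol ether carbon, so that desilylation to the parent ketone takes over. Fallback: setting out from 7, a Mukaiyama aldol addition to chloroacetaldehyde (BF3·OEt2, CH2Cl2, −78 °C) should give the β-hydroxy ketone F8 as a mixture at the carbinol carbon. This mixture does not matter, because Dess–Martin oxidation converts both epimers into 9, where the route is rejoined.

Further compounds
F1 | step 4 | enantiomer of 7 | [C@H]1(CCO[Si](C)(C)C(C)(C)C)[C@H]2C(=O)C[C@H]2CC(O[Si](C)(C)C(C)(C)C)=C1C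
F2 | step 4 | enantiomer of 9 | [C@H]1(CCO[Si](C)(C)C(C)(C)C)[C@H]2C(=O)C[C@H]2CC(=O)[C@]1(C)C(=O)CCl
F3 | step 4 | enantiomer of 10 | [C@H]1(CCO[Si](C)(C)C(C)(C)C)[C@H]2OC(=O)C[C@H]2CC(=O)[C@]1(C)C(=O)CCl
F4 | step 4 | diastereomer of 12 with the (2R)-oxiranyl group on the mirror-image ring | [C@H]1(CCO[Si](C)(C)C(C)(C)C)[C@H]2OC(=O)C[C@H]2CC(=O)[C@]1(C)[C@@H]3CO3
F5 | step 16 | C8–C9 epoxide of 18 | [C@@H]1(CCO[Si](C)(C)C(C)(C)C)[C@H](OC(=O)/C(C)=C\C)[C@H](CCO[Si](C)(C)C(C)(C)C)[C@H]4O[C@H]4[C@@]1(C)[C@@H]3CO3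
F6 | step 16 | C8–C9 epoxide of 19 (epoxy diol) | [C@@H]1(CCO)[C@H](OC(=O)/C(C)=C\C)[C@H](CCO)[C@H]4O[C@H]4[C@@]1(C)[C@@H]3CO3
F7 | step 16 | C8–C9 epoxide of 20 (epoxy dialdehyde) | [C@@H]1(CC=O)[C@H](OC(=O)/C(C)=C\C)[C@H](CC=O)[C@H]4O[C@H]4[C@@]1(C)[C@@H]3CO3
F8 | step 5 | 4-(2-chloro-1-hydroxyethyl)-5-[2-(tert-butyldimethylsilyloxy)ethyl]-4-methylbicyclo[4.2.0]octane-3,7-dione (carbinol epimers) | [C@@H]1(CCO[Si](C)(C)C(C)(C)C)[C@@H]2C(=O)C[C@@H]2CC(=O)[C@@]1(C)C(O)CCl
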